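The isoflavone is cut across its pyranone ring so that O1–C8a, C4–C4a and O1–C2 are all made at once. The A ring carries O1 on C8a and the C4 carbonyl on the adjacent C4a, which in turn neighbours the C5 oxygen: exactly the ortho-difunctionalisation pattern that a 3-alkoxyaryne accepts regioselectively. A 3,5-dimethoxybenzyne, released from an ortho-silyl aryl triflate, inserts into the acyl–oxygen bond of a 2-aryl-3-methoxyacrylic acid, and the phenoxide so formed closes the pyranone by displacing methoxide. Demethylation, O-prenylation of the 7-OH and a [3,3] shift to C8 finish the 1,1-dimethylallyl isoflavone.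

Key step: step 7

Remark on the structure: the target has no stereocentre (the quaternary side-chain carbon bears two identical methyl groups) and no stereogenic double bond. It is therefore a single achiral compound and no enantiocontrol is needed. The only stereo-element in the route, the (E)-alkene of acid 13, is erased in step 7.

Remark on the design: the silyl group of the aryne precursor is placed by carbamate-directed ortho-lithiation. The two positions flanked by the carbamate and a methoxy group are equivalent, so no C2/C4 regiochemical question arises, as it would in a halogenation of the free phenol.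

Numbering used: isoflavone numbering (O1, C2, C3, C4, C4a, C5–C8, C8a; B ring primed).

Step 1
Reactants: 1 3,5-dimethoxyphenol
Product: 2 3,5-dimethoxyphenyl N-isopropylcarbamate
Conditions: i-PrNCO, Et3N (cat.), CH2Cl2, rt
Reagents that add atoms: isopropyl isocyanate, CC(C)N=C=O
Why: Amine-catalysed addition of the phenol to the isocyanate (carbamoylation) should be clean and gives a secondary O-aryl carbamate that directs metalation and is later removable under mild base.

Step 2
Reactants: 2 3,5-dimethoxyphenyl N-isopropylcarbamate
Product: 6 3,5-dimethoxy-2-(trimethylsilyl)phenyl N-isopropylcarbamate, via N-TBS carbamate 3 (not isolated), via ortho-lithiated N-TBS carbamate 4 (not isolated), via N-TBS C-TMS carbamate 5 (not isolated)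
Conditions: TBSOTf (1.1 equiv), TMEDA, Et2O, 0 °C → rt; n-BuLi (2.2 equiv), TMEDA, −78 °C; TMSCl, −78 °C → rt; aq. NaHSO4
Reagents that add atoms: chlorotrimethylsilane, C[Si](C)(C)Cl
Why: In situ N-silylation masks the acidic N–H, so directed ortho-metalation should occur at the carbon flanked by the carbamate and a methoxy group (both such sites are equivalent), after which the aryllithium is C-silylated and the N–Si bond is hydrolysed on work-up.

Step 3
Reactants: 6 3,5-dimethoxy-2-(trimethylsilyl)phenyl N-isopropylcarbamate
Product: 8 3,5-dimethoxy-2-(trimethylsilyl)phenyl trifluoromethanesulfonate, via 3,5-dimethoxy-2-(trimethylsilyl)phenol 7 (not isolated)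
Conditions: DBU, Et2NH, MeCN, 40 °C; then PhNTf2, rt
Reagents that add atoms: N-phenylbis(trifluoromethanesulfonimide), O=S(=O)(N(c1ccccc1)S(=O)(=O)C(F)(F)F)C(F)(F)F
Why: DBU should deprotonate the N–H carbamate, which fragments by E1cB to the phenoxide and isopropyl isocyanate (scavenged by diethylamine as a urea), and the phenoxide is then O-sulfonylated in the same pot (one-pot carbamate cleavage–triflation).

Step 4
Reactants: 9 2,4-dimethoxyphenylacetic acid
Product: 10 methyl 2,4-dimethoxyphenylacetate
Conditions: MeOH, H2SO4 (cat.), reflux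
Reagents that add atoms: methanol, CO
Why: Fischer esterification of an unhindered arylacetic acid in excess methanol should go to completion.

Step 5
Reactants: 10 methyl 2,4-dimethoxyphenylacetate
Product: 12 methyl (E)-2-(2,4-dimethoxyphenyl)-3-methoxyacrylate, via sodium formyl-ester enolate 11 (not isolated)
Conditions: NaH, HCO2Me, THF, 0 °C → rt; then Me2SO4, DMF, rt
Reagents that add atoms: methyl formate, COC=O; dimethyl sulfate, COS(=O)(=O)OC
Why: Crossed Claisen condensation with methyl formate should give the stabilised sodium enolate of the α-formyl ester, which the hard methylating agent alkylates on oxygen to the favoured (E)-β-methoxyacrylate (the geometry is not critical because it is lost in step 7).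

Step 6
Reactants: 12 methyl (E)-2-(2,4-dimethoxyphenyl)-3-methoxyacrylate
Product: 13 (E)-2-(2,4-dimethoxyphenyl)-3-methoxyacrylic acid
Conditions: LiOH·H2O, THF/MeOH/H2O, rt; then 1 M HCl to pH 3, 0 °C
Reagents that add atoms: lithium hydroxide, [Li+].[OH-]
Why: Saponification (BAc2) of the methyl ester should leave the enol ether intact provided the acidification is kept cold and mild.

Step 7
Reactants: 8 3,5-dimethoxy-2-(trimethylsilyl)phenyl trifluoromethanesulfonate; 13 (E)-2-(2,4-dimethoxyphenyl)-3-methoxyacrylic acid
Product: 16 3-(2,4-dimethoxyphenyl)-5,7-dimethoxy-4H-chromen-4-one, via 3,5-dimethoxybenzyne 14 (not isolated), via ortho-acyl phenoxide 15 (not isolated)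
Conditions: CsF (4 equiv), 8 (1.5 equiv), THF, 125 °C, sealed tube
Reagents that add atoms: none
Why: Fluoride removes the silyl group of 8 and triflate departs to give aryne 14, the caesium carboxylate of 13 adds through oxygen to the aryne carbon remote from the 3-methoxy group, and the aryl anion left next to that methoxy group attacks the ester carbonyl through a four-membered alkoxide that collapses to the ortho-acyl phenoxide 15 (O1–C8a and C4–C4a formed). The closest known reaction type is the insertion of arynes into the acyl–oxygen bond of carboxylic acids to give ortho-hydroxyaryl ketones, which with α,β-unsaturated acids continues by intramolecular oxa-Michael addition to chroman-4-ones; the β-methoxy group here only adds a leaving group to that sequence. The pyranone ring closes by 6-endo-trig attack of the phenoxide oxygen on the methoxymethylene carbon (O1–C2) followed by E1cB loss of methoxide, so both alkene geometries should converge on the chromone. No stereocentre is created. Two selectivities are needed: oxygen must bond to the aryne carbon distal to the methoxy group, which the inductive polarisation and distortion of a 3-alkoxyaryne enforce, and the aryl anion must attack the acyl carbon and not the β-carbon or a proton, which the proximity of the acyl carbon, the donor-deactivated β-position and the hot, aprotic, base-rich medium favour.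

Step 8
Reactants: 16 3-(2,4-dimethoxyphenyl)-5,7-dimethoxy-4H-chromen-4-one
Product: 17 3-(2,4-dihydroxyphenyl)-5,7-dihydroxy-4H-chromen-4-one (2'-hydroxygenistein)
Conditions: BBr3 (10 equiv), CH2Cl2, −78 °C → rt; then ice-water
Reagents that add atoms: none
Why: Boron tribromide should cleave all four aryl methyl ethers (Lewis-acid activation, then SN2 attack of bromide on methyl) without harming the chromone, and hydrolytic work-up releases the tetraphenol.

Step 9
Reactants: 17 3-(2,4-dihydroxyphenyl)-5,7-dihydroxy-4H-chromen-4-one; 18 prenyl bromide (1-bromo-3-methylbut-2-ene)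
Product: 19 3-(2,4-dihydroxyphenyl)-5-hydroxy-7-[(3-methylbut-2-en-1-yl)oxy]-4H-chromen-4-one
Conditions: K2CO3 (1.1 equiv), 18 (1.05 equiv), acetone, rt → 40 °C
Reagents that add atoms: none
Why: Williamson etherification with one equivalent of weak base should engage only the 7-OH, the most acidic phenol (vinylogous acid para to the C4 carbonyl), while the 5-OH is held in a hydrogen bond to C4=O and the B-ring phenols remain largely protonated.

Step 10
Reactants: 19 3-(2,4-dihydroxyphenyl)-5-hydroxy-7-[(3-methylbut-2-en-1-yl)oxy]-4H-chromen-4-one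
Product: 20 3-(2,4-dihydroxyphenyl)-5,7-dihydroxy-8-(2-methylbut-3-en-2-yl)-4H-chromen-4-one
Conditions: Eu(fod)3 (10 mol %), NaHCO3, PhCl, 85 °C
Reagents that add atoms: none
Why: A Lewis-acid-promoted aromatic Claisen rearrangement ([3,3]-sigmatropic shift with allylic inversion) should deliver the 1,1-dimethylallyl group to C8, the ortho position favoured in 5-hydroxy-7-allyloxychromones, and tautomerisation restores the 7-OH; the new quaternary carbon carries two methyl groups, so no stereocentre arises.

Compound list
1 | 3,5-dimethoxyphenol | COc1cc(O)cc(OC)c1 | starting material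
2 | 3,5-dimethoxyphenyl N-isopropylcarbamate | COc1cc(OC)cc(OC(=O)NC(C)C)c1 | intermediate
3 | 3,5-dimethoxyphenyl N-(tert-butyldimethylsilyl)-N-isopropylcarbamate | COc1cc(OC)cc(OC(=O)N(C(C)C)[Si](C)(C)C(C)(C)C)c1 | intermediate (not isolated)
4 | 2-lithio-3,5-dimethoxyphenyl N-(tert-butyldimethylsilyl)-N-isopropylcarbamate | [Li]c1c(OC)cc(OC)cc1OC(=O)N(C(C)C)[Si](C)(C)C(C)(C)C | intermediate (not isolated)
5 | 3,5-dimethoxy-2-(trimethylsilyl)phenyl N-(tert-butyldimethylsilyl)-N-isopropylcarbamate | COc1cc(OC)c([Si](C)(C)C)c(OC(=O)N(C(C)C)[Si](C)(C)C(C)(C)C)c1 | intermediate (not isolated)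
6 | 3,5-dimethoxy-2-(trimethylsilyl)phenyl N-isopropylcarbamate | COc1cc(OC)c([Si](C)(C)C)c(OC(=O)NC(C)C)c1 | intermediate
7 | 3,5-dimethoxy-2-(trimethylsilyl)phenol (present as its DBU-H+ phenoxide) | COc1cc(O)c([Si](C)(C)C)c(OC)c1 | intermediate (not isolated)
8 | 3,5-dimethoxy-2-(trimethylsilyl)phenyl trifluoromethanesulfonate | COc1cc(OC)c([Si](C)(C)C)c(OS(=O)(=O)C(F)(F)F)c1 | intermediate
9 | 2,4-dimethoxyphenylacetic acid | COc1ccc(CC(=O)O)c(OC)c1 | starting material
10 | methyl 2,4-dimethoxyphenylacetate | COC(=O)Cc1ccc(OC)cc1OC | intermediate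
11 | sodium enolate of methyl 2-(2,4-dimethoxyphenyl)-3-oxopropanoate (enolate geometry not defined) | COC(=O)C(=C[O-])c1ccc(OC)cc1OC.[Na+] | intermediate (not isolated)
12 | methyl (E)-2-(2,4-dimethoxyphenyl)-3-methoxyacrylate | CO/C=C(/C(=O)OC)c1ccc(OC)cc1OC | intermediate
13 | (E)-2-(2,4-dimethoxyphenyl)-3-methoxyacrylic acid | CO/C=C(/C(=O)O)c1ccc(OC)cc1OC | intermediate
14 | 3,5-dimethoxybenzyne (1,2-didehydro-3,5-dimethoxybenzene) | COC1=CC(OC)=CC#C1 | intermediate (not isolated)
15 | caesium 2-[(E)-2-(2,4-dimethoxyphenyl)-3-methoxyacryloyl]-3,5-dimethoxyphenolate | CO/C=C(/C(=O)c1c([O-])cc(OC)cc1OC)c1ccc(OC)cc1OC.[Cs+] | intermediate (not isolated)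
16 | 3-(2,4-dimethoxyphenyl)-5,7-dimethoxy-4H-chromen-4-one | COc1cc(OC)c2c(=O)c(-c3ccc(OC)cc3OC)coc2c1 | intermediate
17 | 3-(2,4-dihydroxyphenyl)-5,7-dihydroxy-4H-chromen-4-one (2'-hydroxygenistein) | Oc1ccc(-c2coc3cc(O)cc(O)c3c2=O)c(O)c1 | intermediate
18 | prenyl bromide (1-bromo-3-methylbut-2-ene) | CC(C)=CCBr | starting material
19 | 3-(2,4-dihydroxyphenyl)-5-hydroxy-7-[(3-methylbut-2-en-1-yl)oxy]-4H-chromen-4-one | CC(C)=CCOc1cc(O)c2c(=O)c(-c3ccc(O)cc3O)coc2c1 | intermediate
20 | 3-(2,4-dihydroxyphenyl)-5,7-dihydroxy-8-(2-methylbut-3-en-2-yl)-4H-chromen-4-one | C=CC(C)(C)c1c(O)cc(O)c2c(=O)c(-c3ccc(O)cc3O)coc12 | target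

Total step count: 10
Longest linear sequence: 7 steps (steps 1–3 or steps 4–6, then steps 7–10)

Steps most likely to fail

1. Step 7. The acyl group is a hindered, donor-substituted (vinylogous carbonate) carbonyl, so acyl transfer to the aryl anion may be slow. The anion could then be protonated, leaving only an O-aryl ester, or could add in a conjugate sense; the aryne may also be consumed unproductively. Fallback: setting out from 1 and 9, ortho-acylation of the phenol with the arylacetic acid in BF3·OEt2 at 80–90 °C (Friedel–Crafts/Fries type) should give the deoxybenzoin 1-(2-hydroxy-4,6-dimethoxyphenyl)-2-(2,4-dimethoxyphenyl)ethan-1-one F1. Heating F1 with N,N-dimethylformamide dimethyl acetal in toluene at 100 °C should form the enaminone (E)-3-(dimethylamino)-1-(2-hydroxy-4,6-dimethoxyphenyl)-2-(2,4-dimethoxyphenyl)prop-2-en-1-one F2, which cyclises with loss of dimethylamine. The route is rejoined at 16.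

2. Step 10. The [3,3] shift may partly go to C6, the three free phenols and the 5-OH/C4=O chelate may bind the europium so that turnover stalls, and the ortho-(1,1-dimethylallyl)phenol may react further by acid-induced ring closure or prenyl ionisation. Fallback: setting out from 19, acetylation (Ac2O, pyridine, DMAP, rt) should give 4-[5-acetoxy-7-(3-methylbut-2-enyloxy)-4-oxo-4H-chromen-3-yl]-1,3-phenylene diacetate F3. With the 5-OH acylated the A ring behaves like a plain 7-allyloxychromone, for which migration to C8 is the rule. An uncatalysed thermal Claisen rearrangement in N,N-diethylaniline containing acetic anhydride at about 180 °C traps the liberated 7-phenol as it forms, giving 4-[5,7-diacetoxy-8-(2-methylbut-3-en-2-yl)-4-oxo-4H-chromen-3-yl]-1,3-phenylene diacetate F4. Mild methanolysis (K2CO3, MeOH, 0 °C → rt) returns to the route at 20.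

3. Step 9. Once more than one phenol is deprotonated, alkylation may spread to the 4'- and 2'-oxygens or to ring carbon (C6/C8), eroding the mono-ether. Fallback: setting out from 17, a Mitsunobu etherification with 3-methylbut-2-en-1-ol (PPh3, DIAD, THF, 0 °C → rt) runs without added base and should activate only the most acidic phenol. It arrives directly at 19 and makes no new compound (none, F0).

Further compounds
F1 | step 7 | 1-(2-hydroxy-4,6-dimethoxyphenyl)-2-(2,4-dimethoxyphenyl)ethan-1-one | COc1cc(O)c(C(=O)Cc2ccc(OC)cc2OC)c(OC)c1
F2 | step 7 | (E)-3-(dimethylamino)-1-(2-hydroxy-4,6-dimethoxyphenyl)-2-(2,4-dimethoxyphenyl)prop-2-en-1-one | CN(C)/C=C(/C(=O)c1c(O)cc(OC)cc1OC)c1ccc(OC)cc1OC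
F3 | step 10 | 4-[5-acetoxy-7-(3-methylbut-2-enyloxy)-4-oxo-4H-chromen-3-yl]-1,3-phenylene diacetate | CC(C)=CCOc1cc(OC(C)=O)c2c(=O)c(-c3ccc(OC(C)=O)cc3OC(C)=O)coc2c1
F4 | step 10 | 4-[5,7-diacetoxy-8-(2-methylbut-3-en-2-yl)-4-oxo-4H-chromen-3-yl]-1,3-phenylene diacetate | C=CC(C)(C)c1c(OC(C)=O)cc(OC(C)=O)c2c(=O)c(-c3ccc(OC(C)=O)cc3OC(C)=O)coc12
F0 | step 9 | none | none
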